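**Retrosynthetic overview**
1. Ring numbering: C1 (bears the side chain), C2 (=CH), C3 (CHOH), C4 (=CH), C5 (C–OMe), C6 (CHOAc). The route rests on this cyclohexa-1,4-diene with oxygen on C3 and C6 and alkenes C1=C2 and C4=C5: it is a 7-oxabicyclo[2.2.1]hepta-2,5-diene (O bridging C3 and C6) opened with inversion at C6.
2. C6–OAc ⇐ C6–OH ⇐ Mislow–Evans [2,3] shift of a C2 sulfoxide ⇐ anti-SN2′ opening of the C6–O bond of the bicycle by thiophenol (C3–O is kept).
3. Bicycle ⇐ Diels–Alder of 3-methoxyfuran (C3–C6 and the bridging O) with a sulfinyl alkyne (C1, C2); the sulfinyl group is afterwards exchanged for H.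
4. Sulfinyl alkyne ⇐ Andersen sulfinylation of silyl-protected (R)-pentadec-1-yn-4-ol ⇐ (R)-epichlorohydrin, decylmagnesium bromide, lithium acetylide.
5. Ring order: carbocycle and oxygen bridge form together in the cycloaddition; the bridge is cut later and no other ring is made.

Key step: step 5

Remark: the side-chain oxygen (C2′) is carried as a TBS ether through the two organomagnesium steps (4 and 6) and is changed to the acetate only afterwards, because an acetate would not survive them.
Remark: the chiral sulfur reagent is bought as the menthyl sulfinate (both enantiomers are commercial). The ester is chosen to give the (1R,4R) adduct in step 5, and this has to be confirmed experimentally.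
Remark: the homopropargylic alcohol is taken from the chiral pool ((R)-epichlorohydrin) so that its configuration is unambiguous.

**Route**

Step 1
Reactants: 1 (R)-epichlorohydrin; 2 decylmagnesium bromide
Product: 3 (R)-1-chlorotridecan-2-ol
Conditions: CuI (10 mol %), THF/Et2O, −40 → −10 °C; aq NH4Cl
Reagents that add atoms: none
Why: Copper-catalysed SN2 opening of the epoxide by the Grignard reagent at the CH2 terminus; the stereocentre is not involved and stays (R).

Step 2
Reactants: 3 (R)-1-chlorotridecan-2-ol
Product: 5 (R)-pentadec-1-yn-4-ol, via (R)-2-undecyloxirane 4 (not isolated)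
Conditions: LiC≡CH·H2NCH2CH2NH2 (3 equiv), DMSO, 0 °C → rt
Reagents that add atoms: lithium acetylide (ethylenediamine complex), [Li+].[C-]#C
Why: Intramolecular Williamson closure to the terminal epoxide followed by SN2 opening with acetylide at the CH2 carbon; the carbinol centre is untouched in both events.

Step 3
Reactants: 5 (R)-pentadec-1-yn-4-ol
Product: 6 tert-butyldimethyl{[(4R)-pentadec-1-yn-4-yl]oxy}silane
Conditions: TBSCl, imidazole, DMF, rt
Reagents that add atoms: tert-butyldimethylsilyl chloride, CC(C)(C)[Si](C)(C)Cl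
Why: Imidazole-promoted silylation masks the hydroxyl for the organomagnesium chemistry of steps 4 and 6; no stereocentre is affected.

Step 4
Reactants: 6 tert-butyldimethyl{[(4R)-pentadec-1-yn-4-yl]oxy}silane; 7 menthyl p-toluenesulfinate (the enantiomer that delivers 11)
Product: 9 tert-butyldimethyl{[(4R)-1-(p-tolylsulfinyl)pentadec-1-yn-4-yl]oxy}silane, via alkynylmagnesium bromide 8 (not isolated)
Conditions: EtMgBr (1.05 equiv), THF, 40 °C; then added to 7 in toluene, −20 °C
Reagents that add atoms: none
Why: Andersen sulfoxide synthesis: the alkynylmagnesium bromide displaces mentholate at sulfur with inversion, which turns the sulfinate into the alkynyl sulfoxide without touching C4.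

Step 5
Reactants: 9 tert-butyldimethyl{[(4R)-1-(p-tolylsulfinyl)pentadec-1-yn-4-yl]oxy}silane; 10 3-methoxyfuran
Product: 11 (1R,4R)-2-{(2R)-2-[(tert-butyldimethylsilyl)oxy]tridecyl}-6-methoxy-3-(p-tolylsulfinyl)-7-oxabicyclo[2.2.1]hepta-2,5-diene
Conditions: 10 (3 equiv), toluene (2 M), i-Pr2NEt (5 mol %), 45 °C, dark; chromatography on Et3N-deactivated silica
Reagents that add atoms: none
Why: Concerted but asynchronous normal-demand [4+2] cycloaddition (Diels–Alder), the closest known reactions being the additions of furans and cyclopentadiene to 1-alkynyl p-tolyl sulfoxides and sulfones. The furan carbon next to the methoxy group (largest HOMO coefficient, becomes C6) bonds to the alkyne carbon remote from sulfur (largest LUMO coefficient, C1) and the other α-carbon (C3) to the sulfinyl carbon (C2), which fixes the regiochemistry. Both rings close in this one suprafacial event: the six-membered carbocycle by formation of C1–C6 and C2–C3, and the oxygen bridge because the furan oxygen stays bonded to C3 and C6. The bridgehead centres C3 and C6 are tied to each other by the bridge, and which enantiomeric bicycle forms is decided by the sulfinyl group: the diene is expected to add anti to the p-tolyl group with the furan oxygen turned away from the sulfinyl oxygen, which for the appropriate sulfur configuration should lead to the (1R,4R) adduct. This π-facial assignment is a working model and is to be checked on the first run. The amine additive keeps the medium acid-free so that the methoxy-substituted oxanorbornadiene does not isomerise to a phenol.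

Step 6
Reactants: 11 (1R,4R)-2-{(2R)-2-[(tert-butyldimethylsilyl)oxy]tridecyl}-6-methoxy-3-(p-tolylsulfinyl)-7-oxabicyclo[2.2.1]hepta-2,5-diene
Product: 13 (1R,4S)-2-{(2R)-2-[(tert-butyldimethylsilyl)oxy]tridecyl}-6-methoxy-7-oxabicyclo[2.2.1]hepta-2,5-diene, via alkenylmagnesium chloride 12 (not isolated)
Conditions: i-PrMgCl (1.2 equiv), THF, −78 °C, 10 min; MeOH, −78 °C; aq NH4Cl
Reagents that add atoms: none
Why: Sulfoxide–magnesium exchange: i-PrMgCl attacks sulfur and the strained, s-rich bicyclic alkenyl group should leave in preference to p-tolyl; the alkenylmagnesium species cannot β-eliminate the bridging oxygen (that would need a six-membered cyclic allene) and is protonated with no change at C3 or C6.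

Step 7
Reactants: 13 (1R,4S)-2-{(2R)-2-[(tert-butyldimethylsilyl)oxy]tridecyl}-6-methoxy-7-oxabicyclo[2.2.1]hepta-2,5-diene
Product: 15 (2R)-1-[(1R,4S)-6-methoxy-7-oxabicyclo[2.2.1]hepta-2,5-dien-2-yl]tridecan-2-yl acetate, via side-chain alcohol 14 (not isolated)
Conditions: TBAF (1.1 equiv), THF, 0 °C → rt; then Ac2O (3 equiv), DMAP (cat.), 0 °C
Reagents that add atoms: acetic anhydride, CC(=O)OC(C)=O
Why: Fluoride desilylation followed in the same flask by DMAP-catalysed acetylation; both are non-acidic, so the enol ether and the bicycle persist and C2′ keeps its configuration.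

Step 8
Reactants: 15 (2R)-1-[(1R,4S)-6-methoxy-7-oxabicyclo[2.2.1]hepta-2,5-dien-2-yl]tridecan-2-yl acetate
Product: 16 (2R)-1-[(5R,6R)-5-hydroxy-3-methoxy-6-(phenylsulfanyl)cyclohexa-1,3-dien-1-yl]tridecan-2-yl acetate
Conditions: [Rh(cod)Cl]2 (2.5 mol %), dppf (6 mol %), Bu4NI (10 mol %), PhSH (1.5 equiv), THF, 50 °C
Reagents that add atoms: thiophenol, Sc1ccccc1
Why: Proposed new method: rhodium(I) bound on the exo face to the bridging oxygen and the C1=C2 alkene should insert into the C6–O bond in SN2′ fashion (this places the metal at unsubstituted C2, whereas cutting C3–O would place it at fully substituted C1 or C5), the alkoxide is protonated by the thiol, and thiolate attacks the allyl unit at C2 anti to rhodium, so that sulfur ends up trans to the C3 hydroxyl while C3 is untouched; the closest known reaction is the rhodium-catalysed anti-SN2′ opening of oxabenzonorbornadienes by thiols.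

Step 9
Reactants: 16 (2R)-1-[(5R,6R)-5-hydroxy-3-methoxy-6-(phenylsulfanyl)cyclohexa-1,3-dien-1-yl]tridecan-2-yl acetate
Product: 17 (2R)-1-[(5R,6R)-5-[(tert-butyldimethylsilyl)oxy]-3-methoxy-6-(phenylsulfanyl)cyclohexa-1,3-dien-1-yl]tridecan-2-yl acetate
Conditions: TBSCl (1.5 equiv), imidazole (3 equiv), DMF, 0 °C → rt
Reagents that add atoms: tert-butyldimethylsilyl chloride, CC(C)(C)[Si](C)(C)Cl
Why: Imidazole-promoted silylation of the C3 alcohol under buffered conditions, so that only the C6 oxygen is free for the later acetylation and the vinylogous hemiketal-like C3–OH can no longer ionise.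

Step 10
Reactants: 17 (2R)-1-[(5R,6R)-5-[(tert-butyldimethylsilyl)oxy]-3-methoxy-6-(phenylsulfanyl)cyclohexa-1,3-dien-1-yl]tridecan-2-yl acetate
Product: 20 (2R)-1-[(3S,6S)-3-[(tert-butyldimethylsilyl)oxy]-6-hydroxy-5-methoxycyclohexa-1,4-dien-1-yl]tridecan-2-yl acetate, via allylic sulfoxide 18 (not isolated), via allylic sulfenate 19 (not isolated)
Conditions: 2-(phenylsulfonyl)-3-phenyloxaziridine (1.05 equiv), CH2Cl2, −20 → 0 °C; then P(OMe)3 (3 equiv), MeOH, 0 °C → rt
Reagents that add atoms: 2-(phenylsulfonyl)-3-phenyloxaziridine, O=S(=O)(N1OC1c1ccccc1)c1ccccc1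
Why: Chemoselective, acid-free S-oxidation gives the allylic sulfoxide, whose Mislow–Evans [2,3] shift passes oxygen suprafacially from C2 to C6 (same face as sulfur, hence trans to the C3 silyloxy group) while restoring C1=C2; phosphite cleaves the sulfenate irreversibly.

Step 11
Reactants: 20 (2R)-1-[(3S,6S)-3-[(tert-butyldimethylsilyl)oxy]-6-hydroxy-5-methoxycyclohexa-1,4-dien-1-yl]tridecan-2-yl acetate
Product: 21 (2R)-1-[(3S,6S)-6-acetoxy-3-[(tert-butyldimethylsilyl)oxy]-5-methoxycyclohexa-1,4-dien-1-yl]tridecan-2-yl acetate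
Conditions: Ac2O, pyridine, DMAP (cat.), CH2Cl2, 0 °C
Reagents that add atoms: acetic anhydride, CC(=O)OC(C)=O
Why: DMAP-catalysed acetylation of the secondary bis-allylic alcohol under basic conditions, with retention at C6.

Step 12
Reactants: 21 (2R)-1-[(3S,6S)-6-acetoxy-3-[(tert-butyldimethylsilyl)oxy]-5-methoxycyclohexa-1,4-dien-1-yl]tridecan-2-yl acetate
Product: 22 (2R)-1-[(3S,6S)-6-acetoxy-3-hydroxy-5-methoxycyclohexa-1,4-dien-1-yl]tridecan-2-yl acetate
Conditions: TBAF/AcOH (1:1, 2 equiv), THF, 0 °C → rt
Reagents that add atoms: none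
Why: Fluoride-mediated desilylation buffered with acetic acid frees the C3 hydroxyl without strong acid (enol ether, allylic acetate) or strong base (acetates) being present.

**Compound list**
1 | (R)-epichlorohydrin | ClC[C@H]1CO1 | starting material
2 | decylmagnesium bromide | CCCCCCCCCC[Mg]Br | starting material
3 | (R)-1-chlorotridecan-2-ol | CCCCCCCCCCC[C@@H](O)CCl | intermediate
4 | (R)-2-undecyloxirane | CCCCCCCCCCC[C@@H]1CO1 | intermediate (not isolated)
5 | (R)-pentadec-1-yn-4-ol | CCCCCCCCCCC[C@@H](O)CC#C | intermediate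
6 | tert-butyldimethyl{[(4R)-pentadec-1-yn-4-yl]oxy}silane | CCCCCCCCCCC[C@H](CC#C)O[Si](C)(C)C(C)(C)C | intermediate
7 | menthyl p-toluenesulfinate (Andersen reagent; structures 7, 9 and 11 do not show its hand) | CC1CCC(C(C1)OS(=O)c2ccc(C)cc2)C(C)C | starting material
8 | alkynylmagnesium bromide of 6 (MgBr on C1 of the alkyne) | CCCCCCCCCCC[C@H](CC#C[Mg]Br)O[Si](C)(C)C(C)(C)C | intermediate (not isolated)
9 | tert-butyldimethyl{[(4R)-1-(p-tolylsulfinyl)pentadec-1-yn-4-yl]oxy}silane | CCCCCCCCCCC[C@H](CC#CS(=O)c1ccc(C)cc1)O[Si](C)(C)C(C)(C)C | intermediate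
10 | 3-methoxyfuran | COc1ccoc1 | starting material
11 | (1R,4R)-2-{(2R)-2-[(tert-butyldimethylsilyl)oxy]tridecyl}-6-methoxy-3-(p-tolylsulfinyl)-7-oxabicyclo[2.2.1]hepta-2,5-diene | CCCCCCCCCCC[C@H](CC1=C(S(=O)c2ccc(C)cc2)[C@H]3C=C(OC)[C@@H]1O3)O[Si](C)(C)C(C)(C)C | intermediate
12 | alkenylmagnesium chloride: 11 with MgCl in place of the sulfinyl group at C2 | CCCCCCCCCCC[C@H](CC1=C([Mg]Cl)[C@H]2C=C(OC)[C@@H]1O2)O[Si](C)(C)C(C)(C)C | intermediate (not isolated)
13 | (1R,4S)-2-{(2R)-2-[(tert-butyldimethylsilyl)oxy]tridecyl}-6-methoxy-7-oxabicyclo[2.2.1]hepta-2,5-diene | CCCCCCCCCCC[C@H](CC1=C[C@H]2C=C(OC)[C@@H]1O2)O[Si](C)(C)C(C)(C)C | intermediate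
14 | (2R)-1-[(1R,4S)-6-methoxy-7-oxabicyclo[2.2.1]hepta-2,5-dien-2-yl]tridecan-2-ol | CCCCCCCCCCC[C@H](CC1=C[C@H]2C=C(OC)[C@@H]1O2)O | intermediate (not isolated)
15 | (2R)-1-[(1R,4S)-6-methoxy-7-oxabicyclo[2.2.1]hepta-2,5-dien-2-yl]tridecan-2-yl acetate | CCCCCCCCCCC[C@H](CC1=C[C@H]2C=C(OC)[C@@H]1O2)OC(C)=O | intermediate
16 | (2R)-1-[(5R,6R)-5-hydroxy-3-methoxy-6-(phenylsulfanyl)cyclohexa-1,3-dien-1-yl]tridecan-2-yl acetate (C2–SPh trans to C3–OH) | CCCCCCCCCCC[C@H](CC1=CC(OC)=C[C@@H](O)[C@@H]1Sc2ccccc2)OC(C)=O | intermediate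
17 | C3 TBS ether of 16 | CCCCCCCCCCC[C@H](CC1=CC(OC)=C[C@@H](O[Si](C)(C)C(C)(C)C)[C@@H]1Sc2ccccc2)OC(C)=O | intermediate
18 | S-oxide of 17 (both configurations at sulfur) | CCCCCCCCCCC[C@H](CC1=CC(OC)=C[C@@H](O[Si](C)(C)C(C)(C)C)[C@@H]1S(=O)c2ccccc2)OC(C)=O | intermediate (not isolated)
19 | C6 benzenesulfenate: 20 with O–SPh on C6 | CCCCCCCCCCC[C@H](CC1=C[C@H](O[Si](C)(C)C(C)(C)C)C=C(OC)[C@H]1OSc2ccccc2)OC(C)=O | intermediate (not isolated)
20 | (2R)-1-[(3S,6S)-3-[(tert-butyldimethylsilyl)oxy]-6-hydroxy-5-methoxycyclohexa-1,4-dien-1-yl]tridecan-2-yl acetate | CCCCCCCCCCC[C@H](CC1=C[C@H](O[Si](C)(C)C(C)(C)C)C=C(OC)[C@H]1O)OC(C)=O | intermediate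
21 | (2R)-1-[(3S,6S)-6-acetoxy-3-[(tert-butyldimethylsilyl)oxy]-5-methoxycyclohexa-1,4-dien-1-yl]tridecan-2-yl acetate | CCCCCCCCCCC[C@H](CC1=C[C@H](O[Si](C)(C)C(C)(C)C)C=C(OC)[C@H]1OC(C)=O)OC(C)=O | intermediate
22 | (2R)-1-[(3S,6S)-6-acetoxy-3-hydroxy-5-methoxycyclohexa-1,4-dien-1-yl]tridecan-2-yl acetate (CNP0081579.1) | CCCCCCCCCCC[C@H](CC1=C[C@H](O)C=C(OC)[C@H]1OC(C)=O)OC(C)=O | target

**Step count and risks**

Total steps: 12. Longest linear sequence: 12 steps (1 → 22); 2, 7 and 10 are bought.

The three steps most likely to fail: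

Step 8 (labelled step). The catalyst may be taken out of the cycle by chelation of both ring alkenes. The methoxy group may also assist ionisation at C3, so that the wrong C–O bond is cut and the ring aromatises. Attack at C4 in place of C2 would do no harm, since that allylic sulfoxide passes oxygen to C6 on the same face. The fallback uses documented reaction types and sets out from 15. Acid-catalysed addition of methanol to the enol ether (MeOH, PPTS, 0 °C, Et3N quench), as used on 3-methoxyfuran cycloadducts, should give the dimethyl ketal F1. F1 is a 7-oxabicyclo[2.2.1]hept-2-ene with one alkene only, the class of non-aromatic oxabicycles for which rhodium(I)-catalysed anti-SN2′ openings by heteroatom nucleophiles are established. Neither chelation nor methoxy-assisted ionisation is possible in it. Opening with thiophenol under the conditions of step 8 should give the trans hydroxy sulfide F2, and TBSCl/imidazole the silyl ether F3. Loss of methanol from the ketal (TMSOTf, i-Pr2NEt, CH2Cl2, −20 °C; only C4 carries α-hydrogens) then regenerates the dienol ether, and the fallback comes back to the route at 17.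

Step 5 (key step). The internal alkynyl sulfoxide may add too slowly, so that the furan decomposes first, or the sulfinyl group may discriminate the two π-faces poorly. The fallback sets out from 6 and gives up auxiliary control. Lithiation (n-BuLi, THF, −78 °C) and trapping with benzenesulfonyl fluoride should give the alkynyl phenyl sulfone F4, a much stronger dienophile of the kind known to add to furans near room temperature. With 10 it should give the sulfonyl oxanorbornadiene F5 together with its bicycle epimer F6. The two are diastereomers because of the C2′ centre and are to be separated by chromatography; the regiochemistry is set by the methoxy group as before. Buffered sodium amalgam (Na(Hg), Na2HPO4, MeOH/THF, −20 °C), the usual way to use an alkynyl sulfone as an acetylene equivalent, removes the sulfonyl group from F5, and the fallback comes back to the route at 13.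

Step 6. Attack of the Grignard reagent at sulfur may expel the p-tolyl group instead of the bicyclic alkenyl group, or the alkenylmagnesium species may open the strained bicycle before it is protonated. The fallback sets out from 11. Oxidation at sulfur only (TPAP cat., NMO, MeCN, 4 Å MS) should give the sulfone F7. Electron-transfer desulfonylation with buffered sodium amalgam in methanol, where the alkenyl anion is protonated as it forms, then gives 13, where the fallback comes back to the route.

**Further compounds**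
F1 | step 8 | dimethyl ketal of 15: C4H2–C5(OMe)2 in place of the enol ether, bridgeheads as in 15 | CCCCCCCCCCC[C@H](CC1=C[C@H]2CC(OC)(OC)[C@@H]1O2)OC(C)=O
F2 | step 8 | ring-opened F1: C2–SPh trans to C3–OH, C1=C6, C5(OMe)2 | CCCCCCCCCCC[C@H](CC1=CC(OC)(OC)C[C@@H](O)[C@@H]1Sc2ccccc2)OC(C)=O
F3 | step 8 | C3 TBS ether of F2 | CCCCCCCCCCC[C@H](CC1=CC(OC)(OC)C[C@@H](O[Si](C)(C)C(C)(C)C)[C@@H]1Sc2ccccc2)OC(C)=O
F4 | step 5 | tert-butyldimethyl{[(4R)-1-(phenylsulfonyl)pentadec-1-yn-4-yl]oxy}silane | CCCCCCCCCCC[C@H](CC#CS(=O)(=O)c1ccccc1)O[Si](C)(C)C(C)(C)C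
F5 | step 5 | analogue of 11 with phenylsulfonyl at C2, same bicycle configuration | CCCCCCCCCCC[C@H](CC1=C(S(=O)(=O)c2ccccc2)[C@H]3C=C(OC)[C@@H]1O3)O[Si](C)(C)C(C)(C)C
F6 | step 5 | bicycle epimer of F5 (both bridgeheads inverted) | CCCCCCCCCCC[C@H](CC1=C(S(=O)(=O)c2ccccc2)[C@@H]3C=C(OC)[C@H]1O3)O[Si](C)(C)C(C)(C)C
F7 | step 6 | sulfone of 11 (p-tolylsulfonyl at C2) | CCCCCCCCCCC[C@H](CC1=C(S(=O)(=O)c2ccc(C)cc2)[C@H]3C=C(OC)[C@@H]1O3)O[Si](C)(C)C(C)(C)C
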